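**Assumption:** Broussonol D has no stereocentre (the SMILES carries none), so the achiral compound is the target. The only stereo-element in the route is the E-alkene of 12/13, which is consumed in step 10.

## Retrosynthetic overview

1. Target ⇐ global MOM removal ⇐ protected flavonol ⇐ Algar–Flynn–Oyamada closure of a 2'-hydroxychalcone. The pyranone ring is the only ring made, and it is made last.
2. Key disconnection: the C4–C4a aryl–carbonyl bond, formed by a photo-Fries radical-pair 1,3-acyl shift of an aryl cinnamate. The ester oxygen sits next to the prenyl group and becomes O1, which fixes the 8-prenyl regiochemistry.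
3. Aryl cinnamate ⇐ oxidative Heck coupling of the A-ring aryl acrylate with the B-ring arylboronate.
4. A-ring phenol ⇐ resorcinol (MOM protection, Ir C–H borylation/oxidation for the third oxygen, ortho C-prenylation).
5. B-ring boronate ⇐ catechol (MOM protection, directed ortho-metalation/prenylation, Ir C–H borylation).

Reagents (MOMCl, B2pin2, H2O2, bases, catalysts) are not numbered.

## Route

**Step 1**
Reactants: 1 resorcinol
Product: 2 1,3-bis(methoxymethoxy)benzene
Conditions: MOMCl (2.5 equiv), i-Pr2NEt, CH2Cl2, 0 °C → rt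
Reagents that add atoms: chloromethyl methyl ether, COCCl
Why: Williamson-type O-alkylation gives the bis-MOM ether, which is stable to the later base, Ir, Pd, light and peroxide steps.

**Step 2**
Reactants: 2 1,3-bis(methoxymethoxy)benzene
Product: 3 3,5-bis(methoxymethoxy)phenol
Conditions: [Ir(OMe)(cod)]2 (1 mol%), dtbpy (2 mol%), B2pin2 (0.6 equiv), THF, 80 °C; then 30% H2O2, aq NaOH, 0 °C (one pot)
Reagents that add atoms: hydrogen peroxide, OO (supplies the phenolic oxygen; the boron from B2pin2 is lost)
Why: sterically controlled Ir-catalysed C–H borylation occurs only at C5, the one C–H with no ortho substituent, and the arylboronate is oxidised in the same pot to the phenol.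

**Step 3**
Reactants: 3 3,5-bis(methoxymethoxy)phenol; 4 prenyl bromide
Product: 5 3,5-bis(methoxymethoxy)-2-(3-methylbut-2-en-1-yl)phenol
Conditions: NaH (1.05 equiv), toluene, 0 °C; then 4 (1.0 equiv), rt
Reagents that add atoms: none beyond reactant 4 (CC(C)=CCBr)
Why: ortho C-alkylation of a sodium phenoxide in a non-polar solvent (tight ion pair, SN2 at the CH2 terminus) gives the normal prenyl group at either of the two equivalent ortho carbons.

**Step 4**
Reactants: 6 catechol
Product: 7 1,2-bis(methoxymethoxy)benzene
Conditions: NaH, DMF, 0 °C; MOMCl (2.4 equiv), 0 °C → rt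
Reagents that add atoms: chloromethyl methyl ether, COCCl
Why: MOM ether formation protects the catechol and provides the directing group for the next lithiation.

**Step 5**
Reactants: 7 1,2-bis(methoxymethoxy)benzene; 4 prenyl bromide
Product: 8 1,2-bis(methoxymethoxy)-3-(3-methylbut-2-en-1-yl)benzene
Conditions: n-BuLi, TMEDA, THF, 0 °C; CuI (0.2 equiv), −78 °C; then 4, −78 °C → rt
Reagents that add atoms: none beyond reactant 4 (CC(C)=CCBr)
Why: MOM-directed ortho-metalation gives the 3-lithio arene, and copper-mediated SN2 allylation with prenyl bromide installs the linear prenyl group regiospecifically.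

**Step 6**
Reactants: 8 1,2-bis(methoxymethoxy)-3-(3-methylbut-2-en-1-yl)benzene
Product: 9 2-[3,4-bis(methoxymethoxy)-5-(3-methylbut-2-en-1-yl)phenyl]-4,4,5,5-tetramethyl-1,3,2-dioxaborolane
Conditions: [Ir(OMe)(cod)]2 (1.5 mol%), dtbpy (3 mol%), B2pin2 (1.0 equiv), MTBE, 60 °C
Reagents that add atoms: bis(pinacolato)diboron, CC1(C)OB(OC1(C)C)B1OC(C)(C)C(C)(C)O1
Why: Ir-catalysed C–H borylation selects C5, the only C–H flanked by two hydrogens (C4 is ortho to prenyl, C6 ortho to OMOM), and the trisubstituted alkene is expected to be too hindered to hydroborate.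

**Step 7**
Reactants: 5 3,5-bis(methoxymethoxy)-2-(3-methylbut-2-en-1-yl)phenol; 10 acryloyl chloride
Product: 11 3,5-bis(methoxymethoxy)-2-(3-methylbut-2-en-1-yl)phenyl prop-2-enoate
Conditions: Et3N, CH2Cl2, −20 → 0 °C (trace BHT)
Reagents that add atoms: none beyond reactant 10 (C=CC(=O)Cl)
Why: O-acylation of the phenol puts the acyl group on the oxygen next to the prenyl group, the oxygen that will become O1.

**Step 8**
Reactants: 11 aryl acrylate; 9 arylboronate
Product: 12 3,5-bis(methoxymethoxy)-2-(3-methylbut-2-en-1-yl)phenyl (2E)-3-[3,4-bis(methoxymethoxy)-5-(3-methylbut-2-en-1-yl)phenyl]prop-2-enoate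
Conditions: Pd(OAc)2 (5 mol%), 2,9-dimethyl-1,10-phenanthroline (6 mol%), Na2CO3, O2 (1 atm), DMA, 50 °C
Reagents that add atoms: none
Why: Pd(II)-catalysed oxidative (boron) Heck reaction — transmetalation, insertion into the acrylate and β-hydride elimination give the E-cinnamate, and the hindered prenyl alkenes do not compete as Heck acceptors.

**Step 9**
Reactants: 12 aryl cinnamate
Product: 13 (2E)-3-[3,4-bis(methoxymethoxy)-5-(3-methylbut-2-en-1-yl)phenyl]-1-[2-hydroxy-4,6-bis(methoxymethoxy)-3-(3-methylbut-2-en-1-yl)phenyl]prop-2-en-1-one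
Conditions: hν (300 nm), degassed benzene (5 mM), rt
Reagents that add atoms: none
Why: photo-Fries rearrangement — homolysis of the ArO–C(O) bond gives a caged aryloxyl/cinnamoyl radical pair that recombines at C6, the only free ortho carbon (the other carries the prenyl group), and tautomerises to the hydrogen-bonded 2'-hydroxychalcone, so the freed OH is the one adjacent to the prenyl group.

**Step 10**
Reactants: 13 2'-hydroxychalcone
Product: 14 2-[3,4-bis(methoxymethoxy)-5-(3-methylbut-2-en-1-yl)phenyl]-3-hydroxy-5,7-bis(methoxymethoxy)-8-(3-methylbut-2-en-1-yl)-4H-chromen-4-one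
Conditions: 30% H2O2, 2 M aq NaOH, MeOH–THF, 0 °C → rt
Reagents that add atoms: hydrogen peroxide, OO (supplies the 3-OH oxygen)
Why: Algar–Flynn–Oyamada reaction — nucleophilic epoxidation of the enone by HOO⁻, ring closure by the single free 2'-phenoxide and in situ oxidation give the flavonol, while alkaline peroxide leaves the electron-rich prenyl alkenes alone and either enone geometry converges.

**Step 11**
Reactants: 14 tetra-MOM flavonol
Product: 15 broussonol D
Conditions: 3 M aq HCl–MeOH (1:4), 45 °C, Ar, monitored to completion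
Reagents that add atoms: none
Why: acid-catalysed acetal cleavage removes all four MOM groups under conditions mild enough to avoid chroman formation from the ortho-prenyl phenols; no stereocentre is present or created.

## Compound list

1 | resorcinol | Oc1cccc(O)c1 | starting material
2 | 1,3-bis(methoxymethoxy)benzene | COCOc1cccc(OCOC)c1 | intermediate
3 | 3,5-bis(methoxymethoxy)phenol | COCOc1cc(O)cc(OCOC)c1 | intermediate
4 | prenyl bromide (1-bromo-3-methylbut-2-ene) | CC(C)=CCBr | starting material
5 | 3,5-bis(methoxymethoxy)-2-(3-methylbut-2-en-1-yl)phenol | CC(C)=CCc1c(O)cc(OCOC)cc1OCOC | intermediate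
6 | catechol | Oc1ccccc1O | starting material
7 | 1,2-bis(methoxymethoxy)benzene | COCOc1ccccc1OCOC | intermediate
8 | 1,2-bis(methoxymethoxy)-3-(3-methylbut-2-en-1-yl)benzene | CC(C)=CCc1cccc(OCOC)c1OCOC | intermediate
9 | 2-[3,4-bis(methoxymethoxy)-5-(3-methylbut-2-en-1-yl)phenyl]-4,4,5,5-tetramethyl-1,3,2-dioxaborolane | CC(C)=CCc1cc(B2OC(C)(C)C(C)(C)O2)cc(OCOC)c1OCOC | intermediate
10 | acryloyl chloride | C=CC(=O)Cl | starting material
11 | 3,5-bis(methoxymethoxy)-2-(3-methylbut-2-en-1-yl)phenyl prop-2-enoate | C=CC(=O)Oc1cc(OCOC)cc(OCOC)c1CC=C(C)C | intermediate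
12 | 3,5-bis(methoxymethoxy)-2-(3-methylbut-2-en-1-yl)phenyl (2E)-3-[3,4-bis(methoxymethoxy)-5-(3-methylbut-2-en-1-yl)phenyl]prop-2-enoate | COCOc1cc(/C=C/C(=O)Oc2cc(OCOC)cc(OCOC)c2CC=C(C)C)cc(CC=C(C)C)c1OCOC | intermediate
13 | (2E)-3-[3,4-bis(methoxymethoxy)-5-(3-methylbut-2-en-1-yl)phenyl]-1-[2-hydroxy-4,6-bis(methoxymethoxy)-3-(3-methylbut-2-en-1-yl)phenyl]prop-2-en-1-one | COCOc1cc(/C=C/C(=O)c2c(O)c(CC=C(C)C)c(OCOC)cc2OCOC)cc(CC=C(C)C)c1OCOC | intermediate
14 | 2-[3,4-bis(methoxymethoxy)-5-(3-methylbut-2-en-1-yl)phenyl]-3-hydroxy-5,7-bis(methoxymethoxy)-8-(3-methylbut-2-en-1-yl)-4H-chromen-4-one | COCOc1cc(-c2oc3c(CC=C(C)C)c(OCOC)cc(OCOC)c3c(=O)c2O)cc(CC=C(C)C)c1OCOC | intermediate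
15 | broussonol D, 2-[3,4-dihydroxy-5-(3-methylbut-2-en-1-yl)phenyl]-3,5,7-trihydroxy-8-(3-methylbut-2-en-1-yl)-4H-chromen-4-one | CC(C)=CCc1cc(-c2oc3c(CC=C(C)C)c(O)cc(O)c3c(=O)c2O)cc(O)c1O | target

## Summary

Total steps: 11.
Longest linear sequence: 8 (steps 1, 2, 3, 7, 8, 9, 10, 11); the B-ring branch (steps 4–6) joins at step 8.

Three steps most likely to fail:

1. **Step 9 (photo-Fries of the cinnamate).** Risks are E/Z isomerisation and [2+2] chemistry of the cinnamoyl chromophore, the para-acyl isomer from recombination at C4, cage escape back to phenol 5, and inner-filter absorption by the chalcone. Fallback: acetylate 5 and run the photo-Fries on the simple acetate to get 2-hydroxy-4,6-bis(MOM-oxy)-3-prenylacetophenone. Then build the enone by Claisen–Schmidt condensation with the B-ring aldehyde, made from 9 by ipso-bromination and Li/DMF.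

2. **Step 10 (Algar–Flynn–Oyamada).** The 6'-alkoxy group favours aurone formation and over-oxidation is possible. Fallback: close the ring without peroxide by I2 (cat.)/DMSO oxidative cyclisation of 13 to the flavone. Then install the 3-OH by C3-lithiation (LDA), B(OMe)3 and H2O2, which leaves the prenyl alkenes intact.

3. **Step 3 (ortho C-prenylation of 3).** O-prenyl ether, the para (C4) isomer and bis-alkylation will lower the yield. Fallback: O-prenylate 3 (K2CO3, acetone) and move the prenyl group to the ortho carbon by a clay-promoted (montmorillonite K10 or Florisil) [1,3]-O→C shift, accepting one extra step.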